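**Strategy**

- Retrosynthesis: the 3-O protecting group goes last; ring A is cut at C5–C4a (key step) and at C8–C8a, and the C2–C1' bond is cut to a 2-iodopyranone and an arylboronic acid.
- Enabling feature: ring A (C4a, C5, C6, C7, C8, C8a) is hexasubstituted with four contiguous oxygens. C5(OH)–C6(OMe)–C7(OMe)–C8(OMe) are the four carbons of dimethyl squarate, and C4a=C8a is the C5=C6 bond of a 2-aryl-3-oxy-4-pyranone.
- Forward: ring C is bought as 3-hydroxy-4-pyranone, ring B is attached at C2 by Suzuki coupling, and the squarate is attached at pyranone C6 (C8–C8a bond) by magnesiation and 1,2-addition. Ring A is formed last by thermal ring expansion of the four-membered ring (C5–C4a bond).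
- Stereochemistry: the target is achiral; the one stereocentre of the squarate adducts is made racemic and becomes aromatic C8.

Key step: step 6

Remark: TMPMgCl·LiCl is taken as the commercial THF solution with LiCl as a spectator, and the racemic adducts are drawn without stereodescriptors.

**Route**

Step 1
Reactants: 1 3-hydroxy-4H-pyran-4-one (pyromeconic acid)
Product: 2 3-hydroxy-2-iodo-4H-pyran-4-one
Conditions: I2, Na2CO3, H2O, 0 °C to rt
Reagents that add atoms: iodine, II
Why: The carbonate-generated enolate of the 3-hydroxypyranone should be iodinated at C2, the only carbon ortho to the hydroxyl (electrophilic iodination of an enolic hydroxypyranone, as with kojic acid-type substrates).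

Step 2
Reactants: 2 3-hydroxy-2-iodo-4H-pyran-4-one
Product: 3 2-iodo-3-(methoxymethoxy)-4H-pyran-4-one
Conditions: MOMCl, iPr2NEt, CH2Cl2, 0 °C to rt
Reagents that add atoms: chloromethyl methyl ether (MOMCl), COCCl
Why: O-alkylation of the acidic enolic hydroxyl (Williamson-type acetal protection) gives a MOM ether that tolerates the later palladium coupling, amide base, Ag2O/MeI and heat, and is removable with mild acid.

Step 3
Reactants: 3 2-iodo-3-(methoxymethoxy)-4H-pyran-4-one; 4 4-methoxyphenylboronic acid
Product: 5 2-(4-methoxyphenyl)-3-(methoxymethoxy)-4H-pyran-4-one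
Conditions: Pd(PPh3)4 (cat.), K2CO3, 1,4-dioxane/H2O, 85 °C
Reagents that add atoms: none
Why: Suzuki–Miyaura coupling, in which the 2-iodopyranone acts as a vinylogous acyl iodide and should undergo fast oxidative addition to zerovalent palladium, while the MOM ether and the pyranone are inert to aqueous carbonate.

Step 4
Reactants: 5 2-(4-methoxyphenyl)-3-(methoxymethoxy)-4H-pyran-4-one; 6 dimethyl squarate (3,4-dimethoxycyclobut-3-ene-1,2-dione)
Product: 8 4-hydroxy-2,3-dimethoxy-4-[5-(methoxymethoxy)-6-(4-methoxyphenyl)-4-oxo-4H-pyran-2-yl]cyclobut-2-en-1-one (racemic), via 6-chloromagnesio pyranone 7 (not isolated)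
Conditions: TMPMgCl·LiCl, THF, −40 °C; then added to 6 (slight excess), THF, −78 to −40 °C; aq NH4Cl
Reagents that add atoms: none
Why: Deprotonative magnesiation with the Knochel–Hauser base should remove the most acidic ring proton, H6 next to the ring oxygen (the counterpart of chromone H2), and the α-oxyvinyl Grignard 7 then adds 1,2 to one of the two equivalent ketone-like carbonyls of the squarate, the alkoxide formed shielding the second carbonyl; the new quaternary carbinol centre is formed racemic and is erased in step 6.

Step 5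
Reactants: 8 4-hydroxy-2,3-dimethoxy-4-[5-(methoxymethoxy)-6-(4-methoxyphenyl)-4-oxo-4H-pyran-2-yl]cyclobut-2-en-1-one (racemic)
Product: 9 2,3,4-trimethoxy-4-[5-(methoxymethoxy)-6-(4-methoxyphenyl)-4-oxo-4H-pyran-2-yl]cyclobut-2-en-1-one (racemic)
Conditions: MeI, Ag2O, MeCN, rt, dark
Reagents that add atoms: iodomethane, CI
Why: Silver-oxide-promoted O-methylation (Purdie methylation) caps the tertiary carbinol without a free alkoxide, which avoids base-induced opening of the strained β-hydroxy ketone and is the usual way to protect squarate adducts; the stereocentre stays racemic.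

Step 6
Reactants: 9 2,3,4-trimethoxy-4-[5-(methoxymethoxy)-6-(4-methoxyphenyl)-4-oxo-4H-pyran-2-yl]cyclobut-2-en-1-one (racemic)
Product: 12 5-hydroxy-6,7,8-trimethoxy-3-(methoxymethoxy)-2-(4-methoxyphenyl)-4H-chromen-4-one, via dienylketene 10 (not isolated), via cyclohexadienone tautomer 11 (not isolated)
Conditions: toluene (degassed, dilute), 110 °C, Ar
Reagents that add atoms: none
Why: Proposed new method: heating 9 should open the cyclobutenone C1–C4 bond by conrotatory 4π ring opening to the dienylketene 10, whose ketene carbon then bonds to pyranone C5 in a thermal 6π electrocyclization to give 11, and enolization of the doubly activated C4a–H gives the phenol; the closest known reaction type is the Moore-type ring expansion of 4-aryl-, 4-heteroaryl- and 4-(1-alkoxyvinyl)-4-alkoxycyclobutenones from squarates to oxygenated phenols, which has not been run with the cross-conjugated C5=C6 bond of a 4-pyranone as the 2π partner. The ring closed is ring A, by 6π electrocyclic closure that forms the C5–C4a bond, the C8–C8a bond being in place since step 4. Pyranone C5 is the nucleophilic α-carbon of the vinylogous ester and the ketene carbon is the electrophile, so the polarity matches the known enol-ether cases, and the pyranone gives up far less resonance energy than a benzene ring. The selectivity needed is torquoselectivity, with the C4 methoxy turning outward and the pyranonyl inward, which the oxygen donor on C4 secures; a wrongly rotated ketene cannot lactonize through the methyl ether and can only revert to 9, and closure can occur only at C5, the sole free carbon next to the point of attachment. No stereocentre remains, since the racemic quaternary carbon of 9 becomes aromatic C8 and the transient C4a centre of 11 is lost on tautomerization. The step is an isomerization that delivers the chelated 5-OH and the 6,7,8-methoxy pattern directly, with the MOM ether untouched.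

Step 7
Reactants: 12 5-hydroxy-6,7,8-trimethoxy-3-(methoxymethoxy)-2-(4-methoxyphenyl)-4H-chromen-4-one
Product: 13 3,5-dihydroxy-6,7,8-trimethoxy-2-(4-methoxyphenyl)-4H-chromen-4-one (3,5-dihydroxy-6,7,8,4'-tetramethoxyflavone)
Conditions: HCl (cat.), MeOH/THF, 50 °C
Reagents that add atoms: none
Why: Acid-catalysed solvolysis of the MOM acetal (transacetalization to methanol) frees the 3-OH, while the aryl methyl ethers and the hydrogen-bonded 5-OH are inert to dilute HCl.

**Compound list**

1 | 3-hydroxy-4H-pyran-4-one (pyromeconic acid) | O=c1ccocc1O | starting material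
2 | 3-hydroxy-2-iodo-4H-pyran-4-one | O=c1ccoc(I)c1O | intermediate
3 | 2-iodo-3-(methoxymethoxy)-4H-pyran-4-one | COCOc1c(I)occc1=O | intermediate
4 | 4-methoxyphenylboronic acid | COc1ccc(B(O)O)cc1 | starting material
5 | 2-(4-methoxyphenyl)-3-(methoxymethoxy)-4H-pyran-4-one | COCOc1c(-c2ccc(OC)cc2)occc1=O | intermediate
6 | dimethyl squarate (3,4-dimethoxycyclobut-3-ene-1,2-dione) | COC1=C(OC)C(=O)C1=O | starting material
7 | 6-chloromagnesio-2-(4-methoxyphenyl)-3-(methoxymethoxy)-4H-pyran-4-one (not isolated) | COCOc1c(-c2ccc(OC)cc2)oc([Mg]Cl)cc1=O | intermediate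
8 | 4-hydroxy-2,3-dimethoxy-4-[5-(methoxymethoxy)-6-(4-methoxyphenyl)-4-oxo-4H-pyran-2-yl]cyclobut-2-en-1-one (racemic) | COCOc1c(-c2ccc(OC)cc2)oc(C2(O)C(OC)=C(OC)C2=O)cc1=O | intermediate
9 | 2,3,4-trimethoxy-4-[5-(methoxymethoxy)-6-(4-methoxyphenyl)-4-oxo-4H-pyran-2-yl]cyclobut-2-en-1-one (racemic) | COCOc1c(-c2ccc(OC)cc2)oc(C2(OC)C(OC)=C(OC)C2=O)cc1=O | intermediate
10 | (Z)-2,3,4-trimethoxy-4-[5-(methoxymethoxy)-6-(4-methoxyphenyl)-4-oxo-4H-pyran-2-yl]buta-1,3-dien-1-one, the dienylketene with ketenyl and pyranonyl cis (not isolated) | O=C=C(OC)/C(OC)=C(OC)\c1cc(=O)c(OCOC)c(-c2ccc(OC)cc2)o1 | intermediate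
11 | 6,7,8-trimethoxy-3-(methoxymethoxy)-2-(4-methoxyphenyl)-4aH-chromene-4,5-dione, racemic at C4a (not isolated) | COCOC1=C(c2ccc(OC)cc2)OC2=C(OC)C(OC)=C(OC)C(=O)C2C1=O | intermediate
12 | 5-hydroxy-6,7,8-trimethoxy-3-(methoxymethoxy)-2-(4-methoxyphenyl)-4H-chromen-4-one | COCOc1c(-c2ccc(OC)cc2)oc2c(OC)c(OC)c(OC)c(O)c2c1=O | intermediate
13 | 3,5-dihydroxy-6,7,8-trimethoxy-2-(4-methoxyphenyl)-4H-chromen-4-one (3,5-dihydroxy-6,7,8,4'-tetramethoxyflavone) | COc1ccc(-c2oc3c(OC)c(OC)c(OC)c(O)c3c(=O)c2O)cc1 | target

**Step count and risks**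

Total steps: 7. Longest linear sequence: 7 steps (1 to 13).

Steps most likely to fail:

1. Step 6 (ring expansion). The ketene may be consumed by intermolecular pathways (dimerization, acylation of the product phenol) faster than it closes onto the pyranone double bond, or inward rotation of the bulky pyranonyl group may be too slow. The fallback uses known chemistry only, sets out from dimethyl squarate 6 and comes back at target 13; it builds ring A by the established 4-alkenyl variant of the squarate ring expansion and ring C by classical flavone chemistry. 1-Methoxyvinyllithium (methyl vinyl ether, t-BuLi, THF) would be added to 6 at −78 °C to give 4-hydroxy-2,3-dimethoxy-4-(1-methoxyvinyl)cyclobut-2-en-1-one F1. Methylation (MeI, Ag2O, MeCN) would give 2,3,4-trimethoxy-4-(1-methoxyvinyl)cyclobut-2-en-1-one F2, and heating in toluene at 110 °C should give 2,3,4,5-tetramethoxyphenol F3. Acylation at the one free ring position (AcOH, BF3·OEt2, 80 °C) would give 1-(2-hydroxy-3,4,5,6-tetramethoxyphenyl)ethan-1-one F4. Claisen–Schmidt condensation with 4-methoxybenzaldehyde (KOH, EtOH) would give (E)-1-(2-hydroxy-3,4,5,6-tetramethoxyphenyl)-3-(4-methoxyphenyl)prop-2-en-1-one F5. Oxidative cyclization (catalytic I2, DMSO, 130 °C) would give 5,6,7,8-tetramethoxy-2-(4-methoxyphenyl)-4H-chromen-4-one F6; this is preferred to the Algar–Flynn–Oyamada oxidation, which tends to give aurones from 6'-methoxychalcones. Epoxidation of the C2=C3 bond with dimethyldioxirane and acid-induced opening (TsOH) would give 3-hydroxy-5,6,7,8-tetramethoxy-2-(4-methoxyphenyl)-4H-chromen-4-one F7. Chelation-controlled removal of the 5-O-methyl group (BCl3, CH2Cl2, −78 to 0 °C) would then give 13.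

2. Step 4 (magnesiation and squarate addition). Metalation may be incomplete or go partly to C5, the metalated pyranone may attack unmetalated pyranone while both coexist with amide base, and surviving amide may attack the squarate. The fallback sets out from pyranone 5 and comes back at carbinol 8, replacing direct deprotonation–addition by halogen–magnesium exchange. Zincation at C6 with the milder base TMP2Zn·2MgCl2·2LiCl (THF, −30 °C) and iodolysis (I2) would give 6-iodo-2-(4-methoxyphenyl)-3-(methoxymethoxy)-4H-pyran-4-one F8. Iodine–magnesium exchange with iPrMgCl·LiCl (THF, −78 °C) would then generate the Grignard completely and free of amine before 6 is added, giving 8.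

3. Step 5 (O-methylation). The hindered tertiary carbinol may methylate slowly, and prolonged exposure may fragment or open the β-hydroxy cyclobutenone. The fallback sets out from carbinol 8 and comes back at chromone 12, moving the methylation to after the ring expansion. Thermolysis of 8 (degassed toluene, 110 °C, argon) should give the hydroquinone 5,8-dihydroxy-6,7-dimethoxy-3-(methoxymethoxy)-2-(4-methoxyphenyl)-4H-chromen-4-one F9, which would be handled without exposure to air. Mono-O-methylation of the non-chelated 8-OH (MeI, K2CO3, acetone, rt), the 5-OH being hydrogen-bonded to the C4 carbonyl and far less nucleophilic, would give 12.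

Further compounds
F1 | step 6 | 4-hydroxy-2,3-dimethoxy-4-(1-methoxyvinyl)cyclobut-2-en-1-one (racemic) | C=C(OC)C1(O)C(OC)=C(OC)C1=O
F2 | step 6 | 2,3,4-trimethoxy-4-(1-methoxyvinyl)cyclobut-2-en-1-one (racemic) | C=C(OC)C1(OC)C(OC)=C(OC)C1=O
F3 | step 6 | 2,3,4,5-tetramethoxyphenol | COc1cc(O)c(OC)c(OC)c1OC
F4 | step 6 | 1-(2-hydroxy-3,4,5,6-tetramethoxyphenyl)ethan-1-one | CC(=O)c1c(O)c(OC)c(OC)c(OC)c1OC
F5 | step 6 | (E)-1-(2-hydroxy-3,4,5,6-tetramethoxyphenyl)-3-(4-methoxyphenyl)prop-2-en-1-one | COc1ccc(/C=C/C(=O)c2c(O)c(OC)c(OC)c(OC)c2OC)cc1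
F6 | step 6 | 5,6,7,8-tetramethoxy-2-(4-methoxyphenyl)-4H-chromen-4-one | COc1ccc(-c2cc(=O)c3c(OC)c(OC)c(OC)c(OC)c3o2)cc1
F7 | step 6 | 3-hydroxy-5,6,7,8-tetramethoxy-2-(4-methoxyphenyl)-4H-chromen-4-one | COc1ccc(-c2oc3c(OC)c(OC)c(OC)c(OC)c3c(=O)c2O)cc1
F8 | step 4 | 6-iodo-2-(4-methoxyphenyl)-3-(methoxymethoxy)-4H-pyran-4-one | COCOc1c(-c2ccc(OC)cc2)oc(I)cc1=O
F9 | step 5 | 5,8-dihydroxy-6,7-dimethoxy-3-(methoxymethoxy)-2-(4-methoxyphenyl)-4H-chromen-4-one | COCOc1c(-c2ccc(OC)cc2)oc2c(O)c(OC)c(OC)c(O)c2c1=O
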